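**Plan**

- Retrosynthesis, in order: the three phenol acetates; the C3–H and C3a–H bonds (hydrogenation of a C3=C3a enol lactone); the lactone O2–C3 bond (enol lactonization of a γ-keto acid); the aryl–C(=O) bond (acyl cross-coupling); the two oxolane bonds O5–C6 and C4–C3a, which split that ring into formaldehyde and a donor–acceptor cyclopropane; the cyclopropane into an enal and a bromomalonate.
- Enabling feature: in the oxolane ring (O5–C4H2–C3a–C6a–C6), C6 is a benzylic C–O carbon bearing the catechol ring (donor). C3a, joined to it through C6a, bears C3, which can be held at the carboxyl level beside a second, removable carboxyl (geminal acceptor). C6–C6a–C3a is thus a latent cyclopropane and O5=C4H2 is formaldehyde.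
- Forward order: cyclopropane ring (aminocatalysis), oxolane ring by (3+2) annulation with formaldehyde, decarboxylation and aryl ketone, lactone ring as an enol lactone, hydrogenation, deacetylation.
- Stereochemistry: C6 and C6a come from the (R)-diphenylprolinol silyl ether-catalysed trans cyclopropanation. Inversion at C6 in the annulation turns the trans cyclopropane into the 2,3-cis oxolane. C3 and C3a come from syn hydrogenation on the face of H6a.
- The phenols are carried as acetates, which hold both arenes near the donor strength of phenyl in the acid-mediated steps.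

Key step: step 7

Remark: the SMILES is read as (3S,3aS,6S,6aR)-6-(3,4-dihydroxyphenyl)-3-(4-hydroxy-3,5-dimethoxyphenyl)tetrahydro-1H,3H-furo[3,4-c]furan-1-one, in which H3, H3a, H6 and H6a are mutually cis (both aryl groups on the concave face); this numbering is used throughout.

**Step 1**
Reactants: 1 3,4-dihydroxybenzaldehyde
Product: 2 4-formyl-1,2-phenylene diacetate
Conditions: Ac2O, pyridine, DMAP (cat), CH2Cl2, 0 → 25 °C
Reagents that add atoms: acetic anhydride, CC(=O)OC(C)=O
Why: base-catalysed O-acetylation of both phenols should be clean, and the acetates also temper the donor strength of this ring for steps 7 to 12.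

**Step 2**
Reactants: 2 4-formyl-1,2-phenylene diacetate
Product: 3 (E)-3-[3,4-bis(acetyloxy)phenyl]prop-2-enal
Conditions: Ph3P=CHCHO (1.05 equiv), toluene, 80 °C
Reagents that add atoms: (triphenylphosphoranylidene)acetaldehyde, O=CC=P(c1ccccc1)(c1ccccc1)c1ccccc1
Why: Wittig olefination with the stabilised formylmethylene ylide should give the (E)-enal.

**Step 3**
Reactants: 4 dibenzyl propanedioate (dibenzyl malonate)
Product: 5 dibenzyl 2-bromopropanedioate
Conditions: Br2 (1.0 equiv), CH2Cl2, 0 → 25 °C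
Reagents that add atoms: bromine, BrBr
Why: electrophilic α-bromination of the malonate enol, autocatalysed by HBr, should stop at the monobromide with one equivalent of bromine.

**Step 4**
Reactants: 3 (E)-3-[3,4-bis(acetyloxy)phenyl]prop-2-enal; 5 dibenzyl 2-bromopropanedioate
Product: 6 dibenzyl (2R,3S)-2-[3,4-bis(acetyloxy)phenyl]-3-formylcyclopropane-1,1-dicarboxylate
Conditions: (R)-α,α-diphenylprolinol trimethylsilyl ether (20 mol %), 2,6-lutidine (1.1 equiv), CH2Cl2, 25 °C
Reagents that add atoms: none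
Why: aminocatalytic Michael-initiated ring closure (iminium conjugate addition of the bromomalonate, then enamine 3-exo-tet alkylation), in which the CPh2(OSiMe3) group shields one face of the E iminium ion so that the (R)-catalyst should set the aryl-bearing carbon as R, and the alkylation places formyl trans to aryl.

**Step 5**
Reactants: 6 dibenzyl (2R,3S)-2-[3,4-bis(acetyloxy)phenyl]-3-formylcyclopropane-1,1-dicarboxylate
Product: 7 (1S,3R)-3-[3,4-bis(acetyloxy)phenyl]-2,2-bis[(benzyloxy)carbonyl]cyclopropane-1-carboxylic acid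
Conditions: NaClO2, NaH2PO4, 2-methylbut-2-ene, t-BuOH/H2O, 0 → 25 °C
Reagents that add atoms: sodium chlorite, [Na+].[O-]Cl=O
Why: Pinnick oxidation converts the aldehyde into the acid under buffered conditions that should leave the cyclopropane, the acetates and the α-stereocenter untouched.

**Step 6**
Reactants: 7 (1S,3R)-3-[3,4-bis(acetyloxy)phenyl]-2,2-bis[(benzyloxy)carbonyl]cyclopropane-1-carboxylic acid
Product: 8 1,1-dibenzyl 2-tert-butyl (2S,3R)-3-[3,4-bis(acetyloxy)phenyl]cyclopropane-1,1,2-tricarboxylate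
Conditions: tert-butyl 2,2,2-trichloroacetimidate (2 equiv), CH2Cl2/cyclohexane, 25 °C
Reagents that add atoms: tert-butyl 2,2,2-trichloroacetimidate, CC(C)(C)OC(=N)C(Cl)(Cl)Cl
Why: base-free tert-butyl transfer from the imidate, promoted by the acid itself, should give an ester that is orthogonal to the benzyl esters and cleaved by acid in step 11.

**Step 7**
Reactants: 8 1,1-dibenzyl 2-tert-butyl (2S,3R)-3-[3,4-bis(acetyloxy)phenyl]cyclopropane-1,1,2-tricarboxylate
Product: 9 4,4-dibenzyl 3-tert-butyl (2S,3R)-2-[3,4-bis(acetyloxy)phenyl]oxolane-3,4,4-tricarboxylate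
Conditions: paraformaldehyde (5 equiv CH2O), Sn(OTf)2 (10 mol %), ClCH2CH2Cl, 25 → 45 °C
Reagents that add atoms: formaldehyde (supplied as paraformaldehyde), C=O
Why: Sn(OTf)2 binds the geminal diester and polarizes the C(aryl)–C(malonate) bond; the formaldehyde oxygen attacks the benzylic carbon from the rear in an SN2-like step and the tin malonate enolate then closes onto the O-alkylated formaldehyde carbon, so the O1–C2 and C5–C4 bonds of the oxolane form in one operation. The closest known reaction type is the Lewis acid-catalysed (3+2) annulation of 2-aryl cyclopropane-1,1-diesters, including 2,3-disubstituted ones, with aldehydes. The one ring closed is the oxolane, by an aldol-type 5-endo-trig attack of the malonate carbon (enolexo) on the oxocarbenium carbon, the mode that operates in these aldehyde annulations. C2 is set by inversion at the benzylic carbon, which turns the trans aryl/ester relationship of 8 into the 2,3-cis relationship of 9; C3 is carried over unchanged from 8, and C4 and C5 are not stereogenic. The step needs cleavage of the aryl–malonate bond and not of the aryl–C(CO2tBu) bond, which the two-point binding of the geminal diester secures. It also needs inversion and not ionization to a free benzylic cation, which the two acetates secure by holding the donor strength of the ring near that of phenyl.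

**Step 8**
Reactants: 9 4,4-dibenzyl 3-tert-butyl (2S,3R)-2-[3,4-bis(acetyloxy)phenyl]oxolane-3,4,4-tricarboxylate
Product: 11 (4R,5S)-5-[3,4-bis(acetyloxy)phenyl]-4-(tert-butoxycarbonyl)oxolane-3-carboxylic acid as both C3 epimers, via malonic diacid 10 (not isolated)
Conditions: H2 (1 atm), Pd/C (10 wt %), EtOAc, 25 °C; filtration; then toluene, 100 °C
Reagents that add atoms: none
Why: hydrogenolysis of the two benzyl esters followed by thermal decarboxylation of the geminal diacid should give the monoacid, whose C3 configuration does not matter because this carbon becomes trigonal again in step 11.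

**Step 9**
Reactants: 12 4-bromo-2,6-dimethoxyphenol
Product: 13 4-bromo-2,6-dimethoxyphenyl acetate
Conditions: Ac2O, pyridine, DMAP (cat), CH2Cl2, 25 °C
Reagents that add atoms: acetic anhydride, CC(=O)OC(C)=O
Why: O-acetylation protects the phenol in the same form as the other two.

**Step 10**
Reactants: 11 (4R,5S)-5-[3,4-bis(acetyloxy)phenyl]-4-(tert-butoxycarbonyl)oxolane-3-carboxylic acid; 13 4-bromo-2,6-dimethoxyphenyl acetate
Product: 16 tert-butyl (2S,3R)-4-[4-(acetyloxy)-3,5-dimethoxybenzoyl]-2-[3,4-bis(acetyloxy)phenyl]oxolane-3-carboxylate as both C4 epimers, via acid chloride 14 (not isolated), via arylzinc chloride 15 (not isolated)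
Conditions: 11, Me2C=C(Cl)NMe2 (1.2 equiv), CH2Cl2, 0 → 25 °C; 13, Mg, LiCl, ZnCl2, THF, 25 °C; then both, Pd(PPh3)4 (5 mol %), THF, 25 °C
Reagents that add atoms: none
Why: Negishi-type acyl cross-coupling of an arylzinc with an acid chloride should give the aryl ketone, since the neutral chloroenamine spares the tert-butyl ester and magnesium insertion with in situ trapping by ZnCl2 tolerates the aryl acetate.

**Step 11**
Reactants: 16 tert-butyl (2S,3R)-4-[4-(acetyloxy)-3,5-dimethoxybenzoyl]-2-[3,4-bis(acetyloxy)phenyl]oxolane-3-carboxylate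
Product: 18 (6S,6aR)-3-[4-(acetyloxy)-3,5-dimethoxyphenyl]-6-[3,4-bis(acetyloxy)phenyl]-6,6a-dihydro-1H,4H-furo[3,4-c]furan-1-one, via keto acid 17 (not isolated)
Conditions: TFA, CH2Cl2, 0 → 25 °C; evaporation; then Ac2O, HClO4 (cat), EtOAc, 25 °C
Reagents that add atoms: none
Why: acidolysis of the tert-butyl ester followed by acid-catalysed dehydrative enol lactonization of the γ-keto acid should close the lactone ring with both C4 epimers converging on the C3=C3a alkene, while the base-free medium leaves the C6a hydrogen in place.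

**Step 12**
Reactants: 18 (6S,6aR)-3-[4-(acetyloxy)-3,5-dimethoxyphenyl]-6-[3,4-bis(acetyloxy)phenyl]-6,6a-dihydro-1H,4H-furo[3,4-c]furan-1-one
Product: 19 (3S,3aS,6S,6aR)-3-[4-(acetyloxy)-3,5-dimethoxyphenyl]-6-[3,4-bis(acetyloxy)phenyl]tetrahydro-1H,3H-furo[3,4-c]furan-1-one
Conditions: H2 (4 atm), Pd/C (10 wt %), EtOAc, 25 °C
Reagents that add atoms: none
Why: heterogeneous syn hydrogenation of the enol lactone should occur on the face carrying H6a, because the other face is covered by the folded oxolane ring with its C6 aryl group and would lead to a trans-fused bicycle, and this sets C3 and C3a with all four methine hydrogens cis.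

**Step 13**
Reactants: 19 (3S,3aS,6S,6aR)-3-[4-(acetyloxy)-3,5-dimethoxyphenyl]-6-[3,4-bis(acetyloxy)phenyl]tetrahydro-1H,3H-furo[3,4-c]furan-1-one
Product: 20 (3S,3aS,6S,6aR)-6-(3,4-dihydroxyphenyl)-3-(4-hydroxy-3,5-dimethoxyphenyl)tetrahydro-1H,3H-furo[3,4-c]furan-1-one
Conditions: N2H4·H2O (4 equiv), AcOH (4 equiv), THF/MeOH, 0 → 25 °C, argon
Reagents that add atoms: none
Why: buffered hydrazinolysis should remove the three aryl acetates, which are far better acyl donors than the γ-lactone, without generating the phenoxides that would open the benzylic C–O bonds through quinone methides.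

**Compound list**

1 | 3,4-dihydroxybenzaldehyde | O=Cc1ccc(O)c(O)c1 | starting material
2 | 4-formyl-1,2-phenylene diacetate | CC(=O)Oc1ccc(C=O)cc1OC(C)=O | intermediate
3 | (E)-3-[3,4-bis(acetyloxy)phenyl]prop-2-enal | CC(=O)Oc1ccc(/C=C/C=O)cc1OC(C)=O | intermediate
4 | dibenzyl propanedioate | O=C(CC(=O)OCc1ccccc1)OCc1ccccc1 | starting material
5 | dibenzyl 2-bromopropanedioate | O=C(OCc1ccccc1)C(Br)C(=O)OCc1ccccc1 | intermediate
6 | dibenzyl (2R,3S)-2-[3,4-bis(acetyloxy)phenyl]-3-formylcyclopropane-1,1-dicarboxylate | O=C[C@H]1[C@H](c2ccc(OC(C)=O)c(OC(C)=O)c2)C1(C(=O)OCc1ccccc1)C(=O)OCc1ccccc1 | intermediate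
7 | (1S,3R)-3-[3,4-bis(acetyloxy)phenyl]-2,2-bis[(benzyloxy)carbonyl]cyclopropane-1-carboxylic acid | OC(=O)[C@H]1[C@H](c2ccc(OC(C)=O)c(OC(C)=O)c2)C1(C(=O)OCc1ccccc1)C(=O)OCc1ccccc1 | intermediate
8 | 1,1-dibenzyl 2-tert-butyl (2S,3R)-3-[3,4-bis(acetyloxy)phenyl]cyclopropane-1,1,2-tricarboxylate | CC(C)(C)OC(=O)[C@H]1[C@H](c2ccc(OC(C)=O)c(OC(C)=O)c2)C1(C(=O)OCc1ccccc1)C(=O)OCc1ccccc1 | intermediate
9 | 4,4-dibenzyl 3-tert-butyl (2S,3R)-2-[3,4-bis(acetyloxy)phenyl]oxolane-3,4,4-tricarboxylate | CC(C)(C)OC(=O)[C@@H]1C(C(=O)OCc2ccccc2)(C(=O)OCc2ccccc2)CO[C@@H]1c1ccc(OC(C)=O)c(OC(C)=O)c1 | intermediate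
10 | (4R,5S)-5-[3,4-bis(acetyloxy)phenyl]-4-(tert-butoxycarbonyl)oxolane-3,3-dicarboxylic acid | CC(C)(C)OC(=O)[C@@H]1C(C(=O)O)(C(=O)O)CO[C@@H]1c1ccc(OC(C)=O)c(OC(C)=O)c1 | intermediate (not isolated)
11 | (4R,5S)-5-[3,4-bis(acetyloxy)phenyl]-4-(tert-butoxycarbonyl)oxolane-3-carboxylic acid, both C3 epimers | CC(C)(C)OC(=O)[C@@H]1C(C(=O)O)CO[C@@H]1c1ccc(OC(C)=O)c(OC(C)=O)c1 | intermediate
12 | 4-bromo-2,6-dimethoxyphenol | COc1cc(Br)cc(OC)c1O | starting material
13 | 4-bromo-2,6-dimethoxyphenyl acetate | COc1cc(Br)cc(OC)c1OC(C)=O | intermediate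
14 | tert-butyl (2S,3R)-2-[3,4-bis(acetyloxy)phenyl]-4-(carbonochloridoyl)oxolane-3-carboxylate, both C4 epimers | CC(C)(C)OC(=O)[C@@H]1C(C(Cl)=O)CO[C@@H]1c1ccc(OC(C)=O)c(OC(C)=O)c1 | intermediate (not isolated)
15 | [4-(acetyloxy)-3,5-dimethoxyphenyl]zinc chloride | COc1cc([Zn]Cl)cc(OC)c1OC(C)=O | intermediate (not isolated)
16 | tert-butyl (2S,3R)-4-[4-(acetyloxy)-3,5-dimethoxybenzoyl]-2-[3,4-bis(acetyloxy)phenyl]oxolane-3-carboxylate, both C4 epimers | CC(C)(C)OC(=O)[C@@H]1C(C(=O)c2cc(OC)c(OC(C)=O)c(OC)c2)CO[C@@H]1c1ccc(OC(C)=O)c(OC(C)=O)c1 | intermediate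
17 | (2S,3R)-4-[4-(acetyloxy)-3,5-dimethoxybenzoyl]-2-[3,4-bis(acetyloxy)phenyl]oxolane-3-carboxylic acid, both C4 epimers | OC(=O)[C@@H]1C(C(=O)c2cc(OC)c(OC(C)=O)c(OC)c2)CO[C@@H]1c1ccc(OC(C)=O)c(OC(C)=O)c1 | intermediate (not isolated)
18 | (6S,6aR)-3-[4-(acetyloxy)-3,5-dimethoxyphenyl]-6-[3,4-bis(acetyloxy)phenyl]-6,6a-dihydro-1H,4H-furo[3,4-c]furan-1-one | O=C1OC(c2cc(OC)c(OC(C)=O)c(OC)c2)=C2CO[C@H](c3ccc(OC(C)=O)c(OC(C)=O)c3)[C@H]12 | intermediate
19 | (3S,3aS,6S,6aR)-3-[4-(acetyloxy)-3,5-dimethoxyphenyl]-6-[3,4-bis(acetyloxy)phenyl]tetrahydro-1H,3H-furo[3,4-c]furan-1-one | COc1cc([C@H]2OC(=O)[C@@H]3[C@H]2CO[C@@H]3c2ccc(OC(C)=O)c(OC(C)=O)c2)cc(OC)c1OC(C)=O | intermediate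
20 | (3S,3aS,6S,6aR)-6-(3,4-dihydroxyphenyl)-3-(4-hydroxy-3,5-dimethoxyphenyl)tetrahydro-1H,3H-furo[3,4-c]furan-1-one | COc1cc([C@H]2OC(=O)[C@@H]3[C@H]2CO[C@@H]3c2ccc(O)c(O)c2)cc(OC)c1O | target

**Step count**

Total: 13 steps. Longest linear sequence: 11 steps (1, 2, 4, 5, 6, 7, 8, 10, 11, 12, 13); steps 3 and 9 prepare the two side components.

**Steps most likely to fail**

Step 7. The ring opening may be slow, because the cyclopropane bears a weakly donating aryl group and a third ester, while formaldehyde is a poor nucleophile that re-polymerizes under the Lewis acid. Forcing the reaction may open the benzylic carbon by ionization, which would erode the 2,3-cis relationship, or may cleave the tert-butyl ester. The fallback sets out from 6, comes back at 17, and runs the same ring construction with C3 of the cyclopropane at the alcohol oxidation level, so that no third acceptor sits on the ring. Aldehyde 6 is reduced with LiAlH(OtBu)3 (THF, −78 °C) to the hydroxymethyl cyclopropane F1 and silylated (TBDPSCl, imidazole, DMF) to the silyl ether F2. This is a 3-(alkoxymethyl)-2-aryl cyclopropane diester, a type established in lignan-directed aldehyde annulations. Paraformaldehyde and Sn(OTf)2 should then give the oxolane F3. Hydrogenolysis (H2, Pd/C) gives the diacid F4, and warming in toluene gives the monoacid F5. The chloroenamine of step 10 gives the acid chloride F6, and coupling with 15 under Pd(PPh3)4 gives the ketone F7. HF·pyridine frees the hydroxy ketone F8, and TEMPO with PhI(OAc)2 in aqueous MeCN oxidizes the primary alcohol to the keto acid 17, which enters step 11 at its second stage.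

Step 12. Addition of hydrogen to the tetrasubstituted, aryl-conjugated enol ester bond may be slow. Forcing it may cause hydrogenolysis of the benzylic C3–O bond of the product, or migration of the double bond toward C6a on the metal surface. The fallback sets out from 18, comes back at 19, and replaces surface hydrogenation by ionic hydrogenation (Et3SiH, CF3SO3H (cat), CH2Cl2, −40 → 0 °C). Protonation of C3a on the convex face gives the cis-fused acyloxycarbenium ion, and the silane delivers hydride to C3 on the same face. The acetylated aryl group keeps the product lactone from ionizing again. No new isolated compound arises.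

Step 13. Once the phenols are free, the strained all-cis lactone may open, or the C3–O and C6–O bonds may ionize through para-quinone methides, which would epimerize C3 or C6; the hindered 2,6-dimethoxyphenyl acetate may also react slowly. The fallback sets out from 19, comes back at 20, and replaces chemical acyl transfer by enzymatic transesterification (immobilised Candida antarctica lipase B, n-butanol, tert-butyl methyl ether, 35 °C), which works at neutral pH without a free nucleophile or base. No new compound arises.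

**Further compounds**

F1 | step 7 | dibenzyl (2R,3S)-2-[3,4-bis(acetyloxy)phenyl]-3-(hydroxymethyl)cyclopropane-1,1-dicarboxylate | OC[C@H]1[C@H](c2ccc(OC(C)=O)c(OC(C)=O)c2)C1(C(=O)OCc1ccccc1)C(=O)OCc1ccccc1
F2 | step 7 | dibenzyl (2R,3S)-2-[3,4-bis(acetyloxy)phenyl]-3-{[(tert-butyldiphenylsilyl)oxy]methyl}cyclopropane-1,1-dicarboxylate | CC(C)(C)[Si](OC[C@H]1[C@H](c2ccc(OC(C)=O)c(OC(C)=O)c2)C1(C(=O)OCc1ccccc1)C(=O)OCc1ccccc1)(c1ccccc1)c1ccccc1
F3 | step 7 | dibenzyl (4S,5S)-5-[3,4-bis(acetyloxy)phenyl]-4-{[(tert-butyldiphenylsilyl)oxy]methyl}oxolane-3,3-dicarboxylate | CC(C)(C)[Si](OC[C@@H]1C(C(=O)OCc2ccccc2)(C(=O)OCc2ccccc2)CO[C@@H]1c1ccc(OC(C)=O)c(OC(C)=O)c1)(c1ccccc1)c1ccccc1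
F4 | step 7 | (4S,5S)-5-[3,4-bis(acetyloxy)phenyl]-4-{[(tert-butyldiphenylsilyl)oxy]methyl}oxolane-3,3-dicarboxylic acid | CC(C)(C)[Si](OC[C@@H]1C(C(=O)O)(C(=O)O)CO[C@@H]1c1ccc(OC(C)=O)c(OC(C)=O)c1)(c1ccccc1)c1ccccc1
F5 | step 7 | (4S,5S)-5-[3,4-bis(acetyloxy)phenyl]-4-{[(tert-butyldiphenylsilyl)oxy]methyl}oxolane-3-carboxylic acid, both C3 epimers | CC(C)(C)[Si](OC[C@@H]1C(C(=O)O)CO[C@@H]1c1ccc(OC(C)=O)c(OC(C)=O)c1)(c1ccccc1)c1ccccc1
F6 | step 7 | (4S,5S)-5-[3,4-bis(acetyloxy)phenyl]-4-{[(tert-butyldiphenylsilyl)oxy]methyl}oxolane-3-carbonyl chloride, both C3 epimers | CC(C)(C)[Si](OC[C@@H]1C(C(Cl)=O)CO[C@@H]1c1ccc(OC(C)=O)c(OC(C)=O)c1)(c1ccccc1)c1ccccc1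
F7 | step 7 | [4-(acetyloxy)-3,5-dimethoxyphenyl][(4S,5S)-5-[3,4-bis(acetyloxy)phenyl]-4-{[(tert-butyldiphenylsilyl)oxy]methyl}oxolan-3-yl]methanone, both C3 epimers | CC(C)(C)[Si](OC[C@@H]1C(C(=O)c2cc(OC)c(OC(C)=O)c(OC)c2)CO[C@@H]1c1ccc(OC(C)=O)c(OC(C)=O)c1)(c1ccccc1)c1ccccc1
F8 | step 7 | [4-(acetyloxy)-3,5-dimethoxyphenyl][(4S,5S)-5-[3,4-bis(acetyloxy)phenyl]-4-(hydroxymethyl)oxolan-3-yl]methanone, both C3 epimers | OC[C@@H]1C(C(=O)c2cc(OC)c(OC(C)=O)c(OC)c2)CO[C@@H]1c1ccc(OC(C)=O)c(OC(C)=O)c1
F0 | step 12 | none | none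
F0 | step 13 | none | none
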